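At 2.5 h the flask has to be read for two things, the average chain length n and the reacted part c of the free monomer, and n needs the end state first.

- average number of monomer units in a chain (chains begun, living or dead) at 2.5 h
- part of the free monomer that has reacted at 2.5 h

in all of them: initiator 66 mM
- summer: free monomer 0.50 M; transfer agent 10 mM; protic impurity 1 M; run made earlier
- autumn: free monomer 0.75 M; transfer agent 10 mM; protic impurity 1 M; run made earlier
- dusk: free monomer 1 M; transfer agent 10 mM; protic impurity 2 M; run made earlier
- flask: free monomer 1.0 M; transfer agent 10.0 mM; protic impurity 1.00 M; time 2.5 h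

| run | time / min | monomer in chains / % | free monomer / % |
|---|---|---|---|
| summer | 15.0 | 6 | 83 |
| summer | 30.0 | 16 | 67 |
| summer | 50.0 | 25 | 52 |
| summer | 60.0 | 29 | 46 |
| summer | 80.0 | 35 | 35 |
| summer | 90.0 | 38 | 28 |
| autumn | 15.0 | 7 | 83 |
| autumn | 30.0 | 17 | 68 |
| autumn | 50.0 | 24 | 52 |
| autumn | 60.0 | 28 | 43 |
| autumn | 80.0 | 37 | 31 |
| autumn | 90.0 | 39 | 27 |
| dusk | 8.00 | 6 | 86 |
| dusk | 25.0 | 13 | 60 |
| dusk | 40.0 | 18 | 47 |
| dusk | 60.0 | 26 | 29 |
| dusk | 90.0 | 33 | 16 |

(scatter of a reading: 1.5 percentage points)

- the average divides the monomer in chains by the number of chains begun, living and dead together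
- on the list of suspects stand: living end + transfer agent -> dead chain; protic impurity + free monomer -> quenched substrate; free monomer + living end -> monomer in chains + living end; free monomer + initiator -> living end + monomer in chains; initiator -> spent initiator
- the earlier runs do not show the number of chains; that part of a forecast is a guess

I carried one quantity. I took φ as the share of reacted free monomer found as monomer in chains, because n is that monomer over chains begun, and each initiator begins at most one chain.

In slow motion, the summer run gave this. At 15.0 min φ read 35.3%: protic impurity was quenching while, as I read it, living ends were still few. Between 30.0 min and 60.0 min the new monomer went 61.9% into chains, which I took as ends built up from initiator. Transfer agent turns ends into dead chains, but the average counts those too, so that step leaves the divisor unchanged. Last readings: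

| run | free monomer | protic impurity | φ |
|---|---|---|---|
| summer | 0.50 M | 1 M | 52.8% |
| autumn | 0.75 M | 1 M | 53.4% |
| dusk | 1 M | 2 M | 39.3% |

Summer and autumn, charged with the same protic impurity, read close together. Dusk, with more protic impurity and more free monomer than summer, read lower, so two settings differ there. I kept the summer value for the flask, whose protic impurity charge matches summer's. The chain count is unread, so I used its ceiling, the initiator charge. That gave the chain yield y, φ times free monomer charged over initiator charged: 8.00, with n = y·c. Summer free monomer fell roughly pseudo-first-order at 0.0141 min⁻¹, so I expected c = 88.0% and n = 7.04.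

The forecast, noting “The chain count is not measured”, gave n = 10 (7.2 to 18) and c = 84% (80% to 88%), its average above mine.

The flask gave n = 7.96 and c = 87.1%.

    living end + transfer agent → dead chain (kL = 0.0381 M⁻¹ s⁻¹)
    protic impurity + free monomer → quenched substrate (k = 1.14 × 10⁻⁴ M⁻¹ s⁻¹)
    free monomer + living end → monomer in chains + living end, rate k3*[living end]*[free monomer] (k = 0.00269 M⁻¹ s⁻¹)
    free monomer + initiator → living end + monomer in chains (k = 0.00121 M⁻¹ s⁻¹)
    initiator → spent initiator (k = 6.10 × 10⁻⁶ s⁻¹)

At 2.50 h the flask held 59.4% of its reacted monomer in chains, above the summer φ. There y·c gives 6.96, and the flask stands 1.14 times that. For the same flask read at 4.0 h, the summer rate gives c = 96.6%, and y with that factor gives n = 8.83. Computed, it stood at 8.86 and 96.1%.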